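**Retrosynthetic overview**
1. Target 9 ⇒ open the N1–C2 bond and move the C3 bromine back to C2. This gives β,β-dibromo-2-nitrostyrene 6, which is 9 plus two oxygen atoms.
2. 6 ⇒ aldehyde 4 + CBr4 (5). C2 and both pyrrole-ring bromines arrive as one CBr2 unit.
3. 4 ⇒ nitrotoluene 2 (CH3 → CHO through enamine 3) ⇒ 4-bromo-2-nitrotoluene 1 (one ring bromination).
4. Ring order: the benzene ring is bought, and the pyrrole ring is closed last in the C–N bond-forming step.

Assumption: the target is planar and has no stereocentre, so there is no enantiomer to control. The only stereo-elements on the route are the E-enamine 3 and the transient racemic C3 of 8.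

**Step 1**
Reactants: 1 4-bromo-2-nitrotoluene
Product: 2 2,4-dibromo-6-nitrotoluene (1,5-dibromo-2-methyl-3-nitrobenzene)
Conditions: NBS (1.2 equiv), conc. H2SO4, 60 °C, dark, 3 h
Reagents that add atoms: N-bromosuccinimide, O=C1CCC(=O)N1Br
Why: Electrophilic aromatic bromination of a deactivated arene with protonated NBS goes to C6, the only free position that is ortho to the methyl group and meta to the nitro group, whereas C3 and C5 are ortho or para to NO2.

**Step 2**
Reactants: 2 2,4-dibromo-6-nitrotoluene
Product: 4 2,4-dibromo-6-nitrobenzaldehyde, via enamine 3 (not isolated)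
Conditions: DMF-DMA (3 equiv), DMF, 130 °C; then NaIO4 (3 equiv), DMF/H2O, 0 °C to rt
Reagents that add atoms: N,N-dimethylformamide dimethyl acetal, COC(OC)N(C)C (its CH–NMe2 unit stands in 3 and is cleaved off again); sodium periodate NaIO4, [Na+].[O-]I(=O)(=O)=O (aldehyde oxygen)
Why: The methyl group ortho to NO2 is acidic enough to condense with DMF-DMA (first half of a Leimgruber–Batcho sequence), and the electron-rich enamine C=C is then cleaved by periodate without a metal, leaving the nitro group and the aryl bromides untouched.

**Step 3**
Reactants: 4 2,4-dibromo-6-nitrobenzaldehyde; 5 carbon tetrabromide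
Product: 6 1,5-dibromo-2-(2,2-dibromoethenyl)-3-nitrobenzene
Conditions: CBr4 (1.5 equiv), PPh3 (3 equiv), CH2Cl2, 0 °C to rt
Reagents that add atoms: carbon tetrabromide, BrC(Br)(Br)Br
Why: In this Ramirez gem-dibromoolefination (first stage of the Corey–Fuchs sequence), Ph3P=CBr2 made in the flask undergoes a Wittig reaction with the very electrophilic aldehyde, and NO2 and ArBr are inert to PPh3 at this temperature.

**Step 4**
Reactants: 6 1,5-dibromo-2-(2,2-dibromoethenyl)-3-nitrobenzene
Product: 9 2,3,4,6-tetrabromo-1H-indole, via 2,2,4,6-tetrabromo-2H-indole 7 (not isolated), via 2,3,4,6-tetrabromo-3H-indole 8 (not isolated)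
Conditions: 1,2,2,3,4,4-hexamethylphosphetane 1-oxide (15 mol %), PhSiH3 (2.2 equiv), n-BuOAc (0.1 M), 110 °C, N2, dark
Reagents that add atoms: none
Why: Proposed new method: the phosphetane formed by silane reduction of its oxide removes both nitro oxygens in a trivalent/pentavalent phosphorus redox cycle, the resulting aryl nitrenoid closes onto the β-carbon of the gem-dibromoalkene to form the N1–C2 bond and the o-quinoid 2H-indole 7, rearomatisation then drives a suprafacial 1,5-shift (formal 1,2-shift) of one bromine from C2 to C3 to give 8, and 8 tautomerises to 9, so both pyrrole-ring bromines come from the CBr2 unit and no late bromination is needed; both candidates for migration are bromine, so there is no selectivity question, a stray shift to nitrogen would still funnel to the 3-bromo compound, and keeping the halophilic trivalent phosphorus at catalytic level limits bromine abstraction from 7 and 8; the closest known reaction type is the Cadogan–Sundberg reductive cyclisation of β,β-disubstituted 2-nitrostyrenes, which proceeds with 1,2-shift of alkyl, aryl or acyl groups, whereas a halogen shift from a gem-dihaloalkene has not been shown.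

**Compound list**
1 | 4-bromo-2-nitrotoluene | Cc1ccc(Br)cc1[N+](=O)[O-] | starting material
2 | 2,4-dibromo-6-nitrotoluene (1,5-dibromo-2-methyl-3-nitrobenzene) | Cc1c(Br)cc(Br)cc1[N+](=O)[O-] | intermediate
3 | (E)-2-(2,4-dibromo-6-nitrophenyl)-N,N-dimethylethen-1-amine (not isolated) | CN(C)/C=C/c1c(Br)cc(Br)cc1[N+](=O)[O-] | intermediate
4 | 2,4-dibromo-6-nitrobenzaldehyde | O=Cc1c(Br)cc(Br)cc1[N+](=O)[O-] | intermediate
5 | carbon tetrabromide | BrC(Br)(Br)Br | starting material
6 | 1,5-dibromo-2-(2,2-dibromoethenyl)-3-nitrobenzene | BrC(Br)=Cc1c(Br)cc(Br)cc1[N+](=O)[O-] | intermediate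
7 | 2,2,4,6-tetrabromo-2H-indole (not isolated) | BrC1(Br)C=C2C(Br)=CC(Br)=CC2=N1 | intermediate
8 | 2,3,4,6-tetrabromo-3H-indole (racemic at C3, not isolated) | BrC1=Nc2cc(Br)cc(Br)c2C1Br | intermediate
9 | 2,3,4,6-tetrabromo-1H-indole | Brc1cc(Br)c2c(Br)c(Br)[nH]c2c1 | target

**Total step count:** 4. **Longest linear sequence:** 4 (1 → 2 → 4 → 6 → 9).

**Three steps most likely to fail**

Step 4 (the new step). There are three risks.
- The styrene carries two ortho substituents and is twisted, so ring closure may lose out to reduction of the nitrenoid to the aniline.
- Intermediates 7 and 8 are positive-bromine donors and may lose a bromine to phosphine or silane.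
- The product is sensitive to heat, acid and light.

The fallback uses only known chemistry, a Leimgruber–Batcho cyclisation followed by electrophilic dibromination. It sets out from enamine 3, made from 2 as in the first half of step 2 and concentrated instead of being oxidised. Fe powder in AcOH/EtOH at 80 °C reduces the nitro group. The aniline then adds to the enamine and loses dimethylamine to give 4,6-dibromo-1H-indole F1. NBS (2.05 equiv) on SiO2 in CH2Cl2, 0 °C to rt in the dark, brominates C3 and then C2, and the route comes back at 9.

Step 2. The methyl group sits between Br and NO2, so the condensation may be slow or incomplete, and the periodate stage then gives a poor mass balance. The fallback replaces the enamine route with radical functionalisation followed by an N-oxide oxidation, and it sets out from 2. NBS with azobisisobutyronitrile in refluxing PhCF3 gives 1,5-dibromo-2-(bromomethyl)-3-nitrobenzene F2. N-Methylmorpholine N-oxide (3 equiv) with 4 Å molecular sieves in MeCN at rt displaces the bromide, and the alkoxyammonium salt collapses to the aldehyde, coming back at 4.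

Step 3. The aldehyde has two ortho substituents, so the bulky ylide may react sluggishly, and separation from phosphorus by-products may cost material. The fallback is a phosphorus-free, copper-catalysed olefination of the hydrazone, and it sets out from 4. Hydrazine hydrate in DMSO at 0 °C to rt gives (E)-(2,4-dibromo-6-nitrobenzylidene)hydrazine F3; the mixture is kept cold to avoid indazole formation. Treating F3 with CBr4 (5), CuCl (10 mol %) and aqueous NH3 in DMSO at rt releases N2 and comes back at 6.

**Further compounds**
F1 | step 4 | 4,6-dibromo-1H-indole | Brc1cc(Br)c2cc[nH]c2c1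
F2 | step 2 | 1,5-dibromo-2-(bromomethyl)-3-nitrobenzene | BrCc1c(Br)cc(Br)cc1[N+](=O)[O-]
F3 | step 3 | (E)-(2,4-dibromo-6-nitrobenzylidene)hydrazine | N/N=C/c1c(Br)cc(Br)cc1[N+](=O)[O-]
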